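**Retrosynthetic overview**

- Feature: the single benzene ring carries OAc at C1, between OMe (C2) and tridecyl (C6), with the free OH at C4 para to it. An aryl acetate is what Baeyer–Villiger oxidation makes from an aryl methyl ketone, so C1–OAc is read as a former C1–C(=O)CH3, that is 1-(4-hydroxy-2-methoxy-6-tridecylphenyl)ethanone.
- That ketone is cut at C1–C2 and C5–C6. C2–C5 and both ring oxygens come from 1,1-dimethoxy-3-(trimethylsilyloxy)buta-1,3-diene; C1 and C6 come from the triple bond of heptadec-3-yn-2-one. Cycloaddition and loss of methanol build the benzene ring, the only ring, in one operation.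
- Building blocks: the diene from acetyl chloride and 1,1-dichloroethene (acylation, methanolysis, silylation); the ynone from 1-pentadecyne and N-methoxy-N-methylacetamide.
- End game: benzyl protection of C4–OH, Baeyer–Villiger oxygen insertion at C1, hydrogenolysis.

Key step: step 5

Remark on the chemistry: the target is achiral, so no stereocentre has to be set. Ring atoms are numbered C1 (OAc), C2 (OMe), C3 (H), C4 (OH), C5 (H), C6 (tridecyl) in all intermediates.

**Route**

Step 1
Reactants: 1 acetyl chloride; 2 1,1-dichloroethene
Product: 4 4,4-dichlorobut-3-en-2-one, via 4,4,4-trichlorobutan-2-one 3 (not isolated)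
Conditions: AlCl3 (1.1 equiv), CH2Cl2, 0 °C to rt; ice/aq HCl; steam distillation, then distillation
Reagents that add atoms: none
Why: AlCl3-promoted Friedel–Crafts-type acylation of the alkene, in which the acylium ion adds to the CH2 carbon of 2 to give a chlorine-stabilised cation that captures chloride, after which the β-trichloromethyl ketone 3 loses HCl (E1cB) on steam distillation to give the conjugated dichlorovinyl ketone.

Step 2
Reactants: 4 4,4-dichlorobut-3-en-2-one
Product: 5 4,4-dimethoxybut-3-en-2-one
Conditions: NaOMe (2.1 equiv), MeOH, 0 °C to rt; filtration, distillation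
Reagents that add atoms: sodium methoxide, C[O-].[Na+]
Why: Two successive addition–elimination events (nucleophilic vinylic substitution) at the β-carbon of the enone, which behaves as a vinylogous acid chloride, should replace both chlorides by methoxide and give the acyl ketene acetal.

Step 3
Reactants: 5 4,4-dimethoxybut-3-en-2-one
Product: 6 1,1-dimethoxy-3-(trimethylsilyloxy)buta-1,3-diene
Conditions: Me3SiCl, Et3N, ZnCl2 (cat.), toluene, 40 °C; filtration under Ar, vacuum distillation
Reagents that add atoms: chlorotrimethylsilane, C[Si](C)(C)Cl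
Why: Silyl enol ether formation by soft enolisation (ZnCl2 activation, Et3N as base), the standard preparation of Danishefsky-type dienes, can only take place on the CH3 side because the other α-position is the vinylic CH of the ketene acetal.

Step 4
Reactants: 7 1-pentadecyne; 8 N-methoxy-N-methylacetamide
Product: 11 heptadec-3-yn-2-one, via lithium pentadec-1-yn-1-ide 9 (not isolated), via tetrahedral lithium alkoxide adduct 10 (not isolated)
Conditions: n-BuLi, THF, −78 °C; then 8, −78 to 0 °C; inverse quench into cold 1 M aq HCl
Reagents that add atoms: none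
Why: Weinreb ketone synthesis with a lithium acetylide, in which the chelated adduct 10 persists until the cold acidic quench so that only one addition occurs, and the acid protonates the released amine before it can add to the ynone.

Step 5
Reactants: 6 1,1-dimethoxy-3-(trimethylsilyloxy)buta-1,3-diene; 11 heptadec-3-yn-2-one
Product: 14 1-(4-hydroxy-2-methoxy-6-tridecylphenyl)ethanone, via cyclohexa-1,4-diene ketal cycloadduct 12 (not isolated), via aryl trimethylsilyl ether 13 (not isolated)
Conditions: 6 (2 equiv), toluene, 100 °C, sealed tube, Ar; then 1 M aq HCl, THF, rt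
Reagents that add atoms: none
Why: Diene 6 is a ketene acetal and a silyl enol ether at once, so it should react with the acetyl-activated alkyne 11 in a normal-electron-demand Diels–Alder reaction with very uneven bond formation: the CH2 end of 6 attacks the tridecyl-bearing β-carbon of the ynone (C5–C6) and the ketene-acetal carbon then bonds to the α-carbon (C1–C2), giving the cyclohexa-1,4-diene ketal 12. The six-membered carbocycle is thus closed by an intermolecular (4+2) cycloaddition, and at the stepwise extreme the second bond corresponds to 6-exo-trig capture of a dimethoxycarbenium carbon by the allenolate α-carbon. In 12 the C(OMe)2 carbon and the ring CH2 are both doubly allylic and face each other across the ring, so 1,4-elimination of methanol should aromatise it to silyl ether 13, and the dilute acid cleaves the O–Si bond to give phenol 14. The closest known reaction type is the cycloaddition of 1,1-dialkoxy-3-silyloxybutadienes with acetylenic esters and ketones, which gives 2-alkoxy-4-hydroxyaryl carbonyl compounds with this orientation. No stereocentre has to be controlled, because 12 has none and the product is a planar arene. The one selectivity needed is regiochemical, and the substrate pair secures it: the C3 silyloxy group and the two C1 methoxy groups of the diene all raise electron density at the same CH2 terminus, which pairs with the only electrophilic alkyne carbon, so that OMe ends ortho and OH para to the acetyl group with the chain ortho on the other side.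

Step 6
Reactants: 14 1-(4-hydroxy-2-methoxy-6-tridecylphenyl)ethanone
Product: 15 1-[4-(benzyloxy)-2-methoxy-6-tridecylphenyl]ethanone
Conditions: BnBr, K2CO3, DMF, rt
Reagents that add atoms: benzyl bromide, BrCc1ccccc1
Why: Williamson ether synthesis on the C4 phenoxide, the only nucleophile that K2CO3 generates, since the base is too weak to enolise the methyl ketone.

Step 7
Reactants: 15 1-[4-(benzyloxy)-2-methoxy-6-tridecylphenyl]ethanone
Product: 16 4-(benzyloxy)-2-methoxy-6-tridecylphenyl acetate
Conditions: mCPBA (2 equiv), CF3CO2H (cat.), CH2Cl2, 0 °C to rt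
Reagents that add atoms: 3-chloroperoxybenzoic acid (mCPBA), OOC(=O)c1cccc(Cl)c1
Why: Baeyer–Villiger oxidation, in which the Criegee adduct of the ketone (twisted out of the ring plane by the C2 and C6 substituents) should rearrange with migration of the electron-rich 2,4-dialkoxy-6-alkylaryl group in preference to methyl, placing the new oxygen between C1 and the acetyl carbon.

Step 8
Reactants: 16 4-(benzyloxy)-2-methoxy-6-tridecylphenyl acetate
Product: 17 ardisiphenol D (4-hydroxy-2-methoxy-6-tridecylphenyl acetate)
Conditions: H2 (1 atm), 10% Pd/C, EtOAc, rt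
Reagents that add atoms: none
Why: Catalytic hydrogenolysis of the benzylic C–O bond over Pd/C in a neutral aprotic solvent should free the C4 phenol while the aryl acetate, the methyl ether and the arene stay untouched.

**Compound list**

1 | acetyl chloride | CC(=O)Cl | starting material
2 | 1,1-dichloroethene | C=C(Cl)Cl | starting material
3 | 4,4,4-trichlorobutan-2-one | CC(=O)CC(Cl)(Cl)Cl | intermediate
4 | 4,4-dichlorobut-3-en-2-one | CC(=O)C=C(Cl)Cl | intermediate
5 | 4,4-dimethoxybut-3-en-2-one | CC(=O)C=C(OC)OC | intermediate
6 | 1,1-dimethoxy-3-(trimethylsilyloxy)buta-1,3-diene | C=C(O[Si](C)(C)C)C=C(OC)OC | intermediate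
7 | 1-pentadecyne | C#CCCCCCCCCCCCCC | starting material
8 | N-methoxy-N-methylacetamide | CC(=O)N(C)OC | starting material
9 | lithium pentadec-1-yn-1-ide | [Li]C#CCCCCCCCCCCCCC | intermediate
10 | lithium 2-[methoxy(methyl)amino]heptadec-3-yn-2-olate (racemic) | CCCCCCCCCCCCCC#CC(C)(O[Li])N(C)OC | intermediate
11 | heptadec-3-yn-2-one | CCCCCCCCCCCCCC#CC(C)=O | intermediate
12 | 1-[6,6-dimethoxy-2-tridecyl-4-(trimethylsilyloxy)cyclohexa-1,4-dien-1-yl]ethanone | CCCCCCCCCCCCCC1=C(C(C)=O)C(OC)(OC)C=C(O[Si](C)(C)C)C1 | intermediate
13 | 1-[2-methoxy-6-tridecyl-4-(trimethylsilyloxy)phenyl]ethanone | CCCCCCCCCCCCCc1cc(O[Si](C)(C)C)cc(OC)c1C(C)=O | intermediate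
14 | 1-(4-hydroxy-2-methoxy-6-tridecylphenyl)ethanone | CCCCCCCCCCCCCc1cc(O)cc(OC)c1C(C)=O | intermediate
15 | 1-[4-(benzyloxy)-2-methoxy-6-tridecylphenyl]ethanone | CCCCCCCCCCCCCc1cc(OCc2ccccc2)cc(OC)c1C(C)=O | intermediate
16 | 4-(benzyloxy)-2-methoxy-6-tridecylphenyl acetate | CCCCCCCCCCCCCc1cc(OCc2ccccc2)cc(OC)c1OC(C)=O | intermediate
17 | ardisiphenol D (4-hydroxy-2-methoxy-6-tridecylphenyl acetate) | CCCCCCCCCCCCCc1cc(O)cc(OC)c1OC(C)=O | target

**Step count**

Total: 8 steps. Longest linear sequence: 7 steps (steps 1, 2, 3, 5, 6, 7, 8); step 4 is a one-step side branch.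

**Steps most likely to fail, in order of risk**

Step 5 (cycloaddition and aromatisation). The ynone has only one activating group and an alkyl chain on the reacting β-carbon, so the cycloaddition may be slower than thermal oligomerisation or adventitious hydrolysis of the diene. The first C–C bond may also form without ring closure. The fallback is a classical arene route that sets out from acetyl chloride 1 and comes back at 15.
- Wittig olefination of commercial 3,5-dimethoxybenzaldehyde with the ylide from dodecyltriphenylphosphonium bromide (n-BuLi, THF) would give 1,3-dimethoxy-5-(tridec-1-en-1-yl)benzene F1.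
- Hydrogenation (H2, Pd/C, EtOAc) would give 1,3-dimethoxy-5-tridecylbenzene F2.
- Friedel–Crafts acetylation with acetyl chloride 1 (AlCl3, CH2Cl2, 0 °C), directed para to one methoxy group and ortho to the other, would give 1-(2,4-dimethoxy-6-tridecylphenyl)ethanone F3.
- BBr3 (CH2Cl2, −78 °C to rt) would cleave both methyl ethers to 1-(2,4-dihydroxy-6-tridecylphenyl)ethanone F4.
- BnBr and K2CO3 in acetone should alkylate only the C4 phenol, because the C2 phenol is held in a hydrogen bond to the ketone, giving 1-[4-(benzyloxy)-2-hydroxy-6-tridecylphenyl]ethanone F5.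
- MeI and K2CO3 in DMF at 60 °C would then methylate the chelated C2–OH to give 15.

Step 7 (Baeyer–Villiger oxidation). Peracid addition to the doubly ortho-substituted carbonyl group may be slow, so that electrophilic oxidation of the electron-rich ring competes with oxygen insertion. The fallback sets out from 15 and comes back at 16, replacing the ketone oxidation by a Hock-type hydroperoxide rearrangement.
- LiAlH4 (THF, 0 °C) would reduce 15 to racemic 1-[4-(benzyloxy)-2-methoxy-6-tridecylphenyl]ethanol F6.
- H2O2 (50% aq) with catalytic TsOH in MeCN would convert the alcohol, through its stabilised benzylic cation, into 1-[4-(benzyloxy)-2-methoxy-6-tridecylphenyl]ethyl hydroperoxide F7.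
- Under the same acid F7 should undergo aryl migration to oxygen and fragment, with loss of acetaldehyde, to 4-(benzyloxy)-2-methoxy-6-tridecylphenol F8.
- Acetylation with acetyl chloride 1 (Et3N, DMAP cat., CH2Cl2) would give 16.

Step 2 (methanolysis of the dichlorovinyl ketone). Methoxide may attack the carbonyl group and cleave the chain, stop after one substitution, or add a third time. The fallback sets out from ynone 11 and comes back at 15, bypassing steps 1 to 3 with a different four-carbon partner.
- Commercial methyl acetoacetate would be silylated (Me3SiCl, Et3N) to methyl 3-(trimethylsilyloxy)but-2-enoate F9.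
- LiN(i-Pr)2 and Me3SiCl (THF, −78 °C) would convert F9 into 1-methoxy-1,3-bis(trimethylsilyloxy)buta-1,3-diene F10, to be used crude.
- Heating F10 with 11 (toluene, 100 °C) should give, with the same orientation, 1-[6-methoxy-2-tridecyl-4,6-bis(trimethylsilyloxy)cyclohexa-1,4-dien-1-yl]ethanone F11.
- Dilute HCl in THF would hydrolyse the mixed ketal and both silyl ethers of F11 to 1-(2,4-dihydroxy-6-tridecylphenyl)ethanone F4.
- F4 would then be carried through 1-[4-(benzyloxy)-2-hydroxy-6-tridecylphenyl]ethanone F5 to 15 by the selective benzylation and methylation described for step 5.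

**Further compounds**

F1 | step 5 | 1,3-dimethoxy-5-(tridec-1-en-1-yl)benzene (E/Z mixture) | CCCCCCCCCCCC=Cc1cc(OC)cc(OC)c1
F2 | step 5 | 1,3-dimethoxy-5-tridecylbenzene | CCCCCCCCCCCCCc1cc(OC)cc(OC)c1
F3 | step 5 | 1-(2,4-dimethoxy-6-tridecylphenyl)ethanone | CCCCCCCCCCCCCc1cc(OC)cc(OC)c1C(C)=O
F4 | step 5 | 1-(2,4-dihydroxy-6-tridecylphenyl)ethanone | CCCCCCCCCCCCCc1cc(O)cc(O)c1C(C)=O
F5 | step 5 | 1-[4-(benzyloxy)-2-hydroxy-6-tridecylphenyl]ethanone | CCCCCCCCCCCCCc1cc(OCc2ccccc2)cc(O)c1C(C)=O
F6 | step 7 | 1-[4-(benzyloxy)-2-methoxy-6-tridecylphenyl]ethanol (racemic) | CCCCCCCCCCCCCc1cc(OCc2ccccc2)cc(OC)c1C(C)O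
F7 | step 7 | 1-[4-(benzyloxy)-2-methoxy-6-tridecylphenyl]ethyl hydroperoxide (racemic) | CCCCCCCCCCCCCc1cc(OCc2ccccc2)cc(OC)c1C(C)OO
F8 | step 7 | 4-(benzyloxy)-2-methoxy-6-tridecylphenol | CCCCCCCCCCCCCc1cc(OCc2ccccc2)cc(OC)c1O
F9 | step 2 | methyl 3-(trimethylsilyloxy)but-2-enoate | COC(=O)C=C(C)O[Si](C)(C)C
F10 | step 2 | 1-methoxy-1,3-bis(trimethylsilyloxy)buta-1,3-diene | C=C(O[Si](C)(C)C)C=C(OC)O[Si](C)(C)C
F11 | step 2 | 1-[6-methoxy-2-tridecyl-4,6-bis(trimethylsilyloxy)cyclohexa-1,4-dien-1-yl]ethanone (racemic) | CCCCCCCCCCCCCC1=C(C(C)=O)C(OC)(O[Si](C)(C)C)C=C(O[Si](C)(C)C)C1
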